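Ring C of the flavanone is a 2-aryl-2,3-dihydro-4-pyranone whose only stereocentre, C2, is the former formyl carbon of ring B; ring A merely shares the C4a–C8a edge. Ring C is therefore made first. A BINOL–titanium hetero-Diels–Alder reaction of a silyloxydiene with a ring B aldehyde that already carries the benzyl-protected 8-flavonyl unit forms C2–C3 and O1–C8a and sets (S)-C2 in one operation. Ring A is then annulated onto the C4a=C8a enone by bromination and cycloaddition with a 1,1,3-trioxygenated diene, and hydrogenolysis frees the phenols. The aldehyde comes from a chalcone-derived flavone by C8 iodination and Suzuki coupling.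

Key step: step 6

Remark: the aryl–aryl axis between flavone C8 and ring B has no descriptor in the target and is treated as freely rotating, so C2 of the flavanone is the only stereo-element controlled.

Step 1
Reactants: 1 1-(2,6-dihydroxy-4-methoxyphenyl)ethan-1-one
Product: 2 1-[2-(benzyloxy)-6-hydroxy-4-methoxyphenyl]ethan-1-one
Conditions: BnBr (1.05 equiv), K2CO3, acetone, reflux
Reagents that add atoms: benzyl bromide, BrCc1ccccc1
Why: Williamson etherification; after the first alkylation the remaining phenol is locked in a hydrogen bond to the acetyl group, so one equivalent of halide should stop at the mono-ether.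

Step 2
Reactants: 2 1-[2-(benzyloxy)-6-hydroxy-4-methoxyphenyl]ethan-1-one; 3 4-(benzyloxy)benzaldehyde
Product: 4 (E)-1-[2-(benzyloxy)-6-hydroxy-4-methoxyphenyl]-3-[4-(benzyloxy)phenyl]prop-2-en-1-one
Conditions: KOH, EtOH/THF, rt
Reagents that add atoms: none
Why: Claisen–Schmidt condensation of a methyl ketone with a non-enolisable aldehyde should give the E-chalcone; any flavanone formed by oxa-Michael closure converges in step 3.

Step 3
Reactants: 4 (E)-1-[2-(benzyloxy)-6-hydroxy-4-methoxyphenyl]-3-[4-(benzyloxy)phenyl]prop-2-en-1-one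
Product: 5 5-(benzyloxy)-2-[4-(benzyloxy)phenyl]-7-methoxy-4H-chromen-4-one
Conditions: I2 (10 mol%), DMSO, 130 °C
Reagents that add atoms: none
Why: Iodine-catalysed oxidative cyclisation of a 2'-hydroxychalcone (oxa-Michael closure, C3 iodination and loss of HI, with DMSO as terminal oxidant) is a standard flavone synthesis that benzyl ethers tolerate.

Step 4
Reactants: 5 5-(benzyloxy)-2-[4-(benzyloxy)phenyl]-7-methoxy-4H-chromen-4-one
Product: 6 5-(benzyloxy)-2-[4-(benzyloxy)phenyl]-8-iodo-7-methoxy-4H-chromen-4-one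
Conditions: NIS (1.1 equiv), CF3CO2H (cat.), MeCN/CH2Cl2, 0 °C to rt
Reagents that add atoms: N-iodosuccinimide, O=C1CCC(=O)N1I
Why: Electrophilic aromatic iodination of a 5,7-dialkoxyflavone should occur at C8 (para to the C5 ether, ortho to the C7 ether, beside the small ring oxygen), not at C6, which is buttressed by two alkoxy groups, nor on the less activated rings.

Step 5
Reactants: 6 5-(benzyloxy)-2-[4-(benzyloxy)phenyl]-8-iodo-7-methoxy-4H-chromen-4-one; 7 (5-formyl-2-methoxyphenyl)boronic acid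
Product: 8 3-{5-(benzyloxy)-2-[4-(benzyloxy)phenyl]-7-methoxy-4-oxo-4H-chromen-8-yl}-4-methoxybenzaldehyde
Conditions: Pd(OAc)2 (5 mol%), 2-dicyclohexylphosphino-2',6'-dimethoxybiphenyl (10 mol%), K3PO4, toluene/H2O, 90 °C
Reagents that add atoms: none
Why: Suzuki–Miyaura coupling; the bulky electron-rich biarylphosphine should promote oxidative addition of the hindered iodide to zerovalent palladium and reductive elimination of the tri-ortho-substituted biaryl, and the formyl group is tolerated.

Step 6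
Reactants: 8 3-{5-(benzyloxy)-2-[4-(benzyloxy)phenyl]-7-methoxy-4-oxo-4H-chromen-8-yl}-4-methoxybenzaldehyde; 9 (E)-1-methoxy-3-(trimethylsilyloxy)buta-1,3-diene
Product: 11 (2S)-2-(3-{5-(benzyloxy)-2-[4-(benzyloxy)phenyl]-7-methoxy-4-oxo-4H-chromen-8-yl}-4-methoxyphenyl)-2,3-dihydro-4H-pyran-4-one, via silyl aldol adduct 10 (not isolated)
Conditions: Ti(OiPr)4 (20 mol%), (S)-BINOL (40 mol%), CF3CO2H (cat.), 4 Å MS, toluene/CH2Cl2, −20 °C; then CF3CO2H, CH2Cl2, 0 °C to rt
Reagents that add atoms: none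
Why: The BINOL-ligated tetravalent titanium centre activates the formyl group and the CH2 terminus of diene 9 adds to the carbonyl carbon in a Mukaiyama aldol event (C2–C3), the silyl group passing to oxygen to give 10; trifluoroacetic acid then frees the C2 oxygen, which closes onto the methoxy-bearing carbon (O1–C8a), and methanol is expelled to leave the enone. The closest known reaction type is the BINOL–titanium-catalysed hetero-Diels–Alder reaction, in its aldol–cyclisation form, of aromatic aldehydes with 1-methoxy-3-silyloxybutadiene. Ring C closes in the 6-endo-trig mode as an oxa-Michael addition–elimination. C2 is set by the ligand: the (S)-BINOL complex is expected to leave the Si face of the aldehyde open, which corresponds to (S) at C2, and the antipodal ligand is equally available should the sense prove opposite. The step needs chemoselectivity for the formyl group and a clean enantioface choice; the flavone carbonyl is a vinylogous ester and no heterodienophile, the aldehyde has no α-hydrogen, and both phenols are capped as benzyl ethers so that no acidic OH exchanges onto titanium.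

Step 7
Reactants: 11 (2S)-2-(3-{5-(benzyloxy)-2-[4-(benzyloxy)phenyl]-7-methoxy-4-oxo-4H-chromen-8-yl}-4-methoxyphenyl)-2,3-dihydro-4H-pyran-4-one
Product: 12 (2S)-5-bromo-2-(3-{5-(benzyloxy)-2-[4-(benzyloxy)phenyl]-7-methoxy-4-oxo-4H-chromen-8-yl}-4-methoxyphenyl)-2,3-dihydro-4H-pyran-4-one
Conditions: NBS (1.05 equiv), CH2Cl2, 0 °C, dark
Reagents that add atoms: N-bromosuccinimide, O=C1CCC(=O)N1Br
Why: Electrophilic α-bromination of a vinylogous ester (attack of the enol ether carbon C4a on bromine, then loss of the proton) should outpace substitution on the aromatic rings because the non-aromatic enol ether is the most nucleophilic site, and the neutral conditions leave C2 untouched.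

Step 8
Reactants: 13 methyl (E)-3-methoxybut-2-enoate
Product: 14 1,3-dimethoxy-1-(trimethylsilyloxy)buta-1,3-diene
Conditions: LiN(iPr)2, THF, −78 °C; then Me3SiCl, −78 °C to rt
Reagents that add atoms: chlorotrimethylsilane, C[Si](C)(C)Cl
Why: γ-Deprotonation of the β-methoxy enoate and O-silylation of the dienolate is the standard preparation of this silyl ketene acetal diene; the geometry of its acetal double bond is immaterial.

Step 9
Reactants: 12 (2S)-5-bromo-2-(3-{5-(benzyloxy)-2-[4-(benzyloxy)phenyl]-7-methoxy-4-oxo-4H-chromen-8-yl}-4-methoxyphenyl)-2,3-dihydro-4H-pyran-4-one; 14 1,3-dimethoxy-1-(trimethylsilyloxy)buta-1,3-diene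
Product: 16 (2S)-2-(3-{5-(benzyloxy)-2-[4-(benzyloxy)phenyl]-7-methoxy-4-oxo-4H-chromen-8-yl}-4-methoxyphenyl)-5-hydroxy-7-methoxy-2,3-dihydro-4H-chromen-4-one, via bromo cycloadduct 15 (not isolated)
Conditions: 14 (4 equiv), propylene oxide (5 equiv), toluene, 100 °C, sealed tube; then 1 M HCl, THF, 0 °C
Reagents that add atoms: none
Why: Proposed new method: the α-bromine lowers the LUMO of the vinylogous ester so that the CH2 terminus of diene 14, its most nucleophilic carbon, should bond to the β-carbon C8a while the ketene acetal carbon bonds to C4a (concerted Diels–Alder, or Michael addition then ring closure), after which adduct 15 loses methanol from the silyl ketal, tautomerises to a cyclohexadienol and aromatises by syn loss of HBr (trapped by propylene oxide), the acid work-up freeing the C5 phenol and leaving OMe at C7; the closest known reaction type is the regioselective benzannulation of halo-quinones and α-bromo enones with 1,1,3-trioxygenated silyloxydienes, and the base-free conditions keep C2 from epimerising through retro-oxa-Michael opening.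

Step 10
Reactants: 16 (2S)-2-(3-{5-(benzyloxy)-2-[4-(benzyloxy)phenyl]-7-methoxy-4-oxo-4H-chromen-8-yl}-4-methoxyphenyl)-5-hydroxy-7-methoxy-2,3-dihydro-4H-chromen-4-one
Product: 17 (2S)-5-hydroxy-2-{3-[5-hydroxy-2-(4-hydroxyphenyl)-7-methoxy-4-oxo-4H-chromen-8-yl]-4-methoxyphenyl}-7-methoxy-2,3-dihydro-4H-chromen-4-one
Conditions: H2 (1 atm), 10% Pd/C, EtOAc/THF, rt
Reagents that add atoms: none
Why: Hydrogenolysis of the two aryl benzyl ethers under neutral conditions should free both phenols while the methyl ethers, the flavone double bond and the C2 configuration are retained.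

Compound list
1 | 1-(2,6-dihydroxy-4-methoxyphenyl)ethan-1-one | CC(=O)c1c(O)cc(OC)cc1O | starting material
2 | 1-[2-(benzyloxy)-6-hydroxy-4-methoxyphenyl]ethan-1-one | CC(=O)c1c(O)cc(OC)cc1OCc1ccccc1 | intermediate
3 | 4-(benzyloxy)benzaldehyde | O=Cc1ccc(OCc2ccccc2)cc1 | starting material
4 | (E)-1-[2-(benzyloxy)-6-hydroxy-4-methoxyphenyl]-3-[4-(benzyloxy)phenyl]prop-2-en-1-one | O=C(/C=C/c1ccc(OCc2ccccc2)cc1)c1c(O)cc(OC)cc1OCc1ccccc1 | intermediate
5 | 5-(benzyloxy)-2-[4-(benzyloxy)phenyl]-7-methoxy-4H-chromen-4-one | COc1cc(OCc2ccccc2)c2c(=O)cc(-c3ccc(OCc4ccccc4)cc3)oc2c1 | intermediate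
6 | 5-(benzyloxy)-2-[4-(benzyloxy)phenyl]-8-iodo-7-methoxy-4H-chromen-4-one | COc1cc(OCc2ccccc2)c2c(=O)cc(-c3ccc(OCc4ccccc4)cc3)oc2c1I | intermediate
7 | (5-formyl-2-methoxyphenyl)boronic acid | COc1ccc(C=O)cc1B(O)O | starting material
8 | 3-{5-(benzyloxy)-2-[4-(benzyloxy)phenyl]-7-methoxy-4-oxo-4H-chromen-8-yl}-4-methoxybenzaldehyde | O=Cc1ccc(OC)c(-c2c(OC)cc(OCc3ccccc3)c3c(=O)cc(-c4ccc(OCc5ccccc5)cc4)oc23)c1 | intermediate
9 | (E)-1-methoxy-3-(trimethylsilyloxy)buta-1,3-diene | CO/C=C/C(=C)O[Si](C)(C)C | starting material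
10 | (1E,5S)-5-(3-{5-(benzyloxy)-2-[4-(benzyloxy)phenyl]-7-methoxy-4-oxo-4H-chromen-8-yl}-4-methoxyphenyl)-1-methoxy-5-(trimethylsilyloxy)pent-1-en-3-one (not isolated) | CO/C=C/C(=O)C[C@H](O[Si](C)(C)C)c1ccc(OC)c(-c2c(OC)cc(OCc3ccccc3)c3c(=O)cc(-c4ccc(OCc5ccccc5)cc4)oc23)c1 | intermediate
11 | (2S)-2-(3-{5-(benzyloxy)-2-[4-(benzyloxy)phenyl]-7-methoxy-4-oxo-4H-chromen-8-yl}-4-methoxyphenyl)-2,3-dihydro-4H-pyran-4-one | O=C1C=CO[C@H](c2ccc(OC)c(-c3c(OC)cc(OCc4ccccc4)c4c(=O)cc(-c5ccc(OCc6ccccc6)cc5)oc34)c2)C1 | intermediate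
12 | (2S)-5-bromo-2-(3-{5-(benzyloxy)-2-[4-(benzyloxy)phenyl]-7-methoxy-4-oxo-4H-chromen-8-yl}-4-methoxyphenyl)-2,3-dihydro-4H-pyran-4-one | O=C1C(Br)=CO[C@H](c2ccc(OC)c(-c3c(OC)cc(OCc4ccccc4)c4c(=O)cc(-c5ccc(OCc6ccccc6)cc5)oc34)c2)C1 | intermediate
13 | methyl (E)-3-methoxybut-2-enoate | CO/C(C)=C/C(=O)OC | starting material
14 | 1,3-dimethoxy-1-(trimethylsilyloxy)buta-1,3-diene | C=C(OC)C=C(OC)O[Si](C)(C)C | intermediate
15 | (2S)-4a-bromo-2-(3-{5-(benzyloxy)-2-[4-(benzyloxy)phenyl]-7-methoxy-4-oxo-4H-chromen-8-yl}-4-methoxyphenyl)-5,7-dimethoxy-5-(trimethylsilyloxy)-2,3,4a,5,8,8a-hexahydro-4H-chromen-4-one, cis-fused, diastereomer mixture at C4a, C5 and C8a (not isolated) | COC1=CC(OC)(O[Si](C)(C)C)C2(Br)C(=O)C[C@@H](c3ccc(OC)c(-c4c(OC)cc(OCc5ccccc5)c5c(=O)cc(-c6ccc(OCc7ccccc7)cc6)oc45)c3)OC2C1 | intermediate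
16 | (2S)-2-(3-{5-(benzyloxy)-2-[4-(benzyloxy)phenyl]-7-methoxy-4-oxo-4H-chromen-8-yl}-4-methoxyphenyl)-5-hydroxy-7-methoxy-2,3-dihydro-4H-chromen-4-one | COc1cc(O)c2c(c1)O[C@H](c1ccc(OC)c(-c3c(OC)cc(OCc4ccccc4)c4c(=O)cc(-c5ccc(OCc6ccccc6)cc5)oc34)c1)CC2=O | intermediate
17 | (2S)-5-hydroxy-2-{3-[5-hydroxy-2-(4-hydroxyphenyl)-7-methoxy-4-oxo-4H-chromen-8-yl]-4-methoxyphenyl}-7-methoxy-2,3-dihydro-4H-chromen-4-one | COc1cc(O)c2c(c1)O[C@H](c1ccc(OC)c(-c3c(OC)cc(O)c4c(=O)cc(-c5ccc(O)cc5)oc34)c1)CC2=O | target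

Total step count: 10. Longest linear sequence: 9 steps (steps 1 to 7, 9 and 10); step 8 is a one-step side branch.

Steps most likely to fail

Step 9. The bromo-enone is a push-pull alkene and may add the diene too slowly, so that the diene is lost to hydrolysis or oligomerisation. The tertiary bromide of the adduct may also be removed reductively, after which β-elimination of O1 would open ring C, or the aromatisation may stall before HBr is lost. The fallback uses only established flavanone chemistry and sets out from aldehyde 8 and acetophenone 2. Claisen–Schmidt condensation (KOH, EtOH/THF, rt) should give the 2'-hydroxychalcone F1. Oxa-Michael closure (NaOAc, EtOH, reflux) should give the racemic 5-benzyloxyflavanone F2. Preparative chromatography on a cellulose tris(3,5-dimethylphenylcarbamate) phase should deliver the (2S)-flavanone F3. Hydrogenolysis of its three benzyl ethers (H2, 10% Pd/C, EtOAc/THF) returns to the route at target 17. In this variant C2 is secured by resolution instead of catalysis.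

Step 6. The pyranone carbonyl and the neighbouring benzyloxy group of the flavone may sequester titanium, and the electron-rich aldehyde may react slowly enough for uncatalysed addition to erode the enantioface selectivity. The fallback replaces catalytic Lewis-acid control by a stoichiometric chiral boron enolate and sets out from 8. (E)-4-Methoxybut-3-en-2-one is enolised with B-chlorodiisopinocampheylborane and iPr2NEt (Et2O, −78 °C), using the antipode of the borane that delivers Si-face attack. Aldol addition to 8 and mild work-up should give the hydroxy enone F4, and CF3CO2H in CH2Cl2 closes it with loss of methanol to rejoin the route at dihydropyranone 11.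

Step 7. The electrophilic bromine source may also attack flavone C6 or ring B, or brominate twice. The fallback introduces the halogen by an amine-mediated α-iodination, which leaves electron-rich arenes alone. It sets out from 11: I2 and pyridine in CH2Cl2 at rt should give the iodo enone F5. F5 is then taken through the conditions of step 9 with diene 14, via the iodo cycloadduct F6 (not isolated) and loss of HI in place of HBr, and returns to the route at flavanone 16.

Further compounds
F1 | step 9 | (E)-1-[2-(benzyloxy)-6-hydroxy-4-methoxyphenyl]-3-(3-{5-(benzyloxy)-2-[4-(benzyloxy)phenyl]-7-methoxy-4-oxo-4H-chromen-8-yl}-4-methoxyphenyl)prop-2-en-1-one | O=C(/C=C/c1ccc(OC)c(-c2c(OC)cc(OCc3ccccc3)c3c(=O)cc(-c4ccc(OCc5ccccc5)cc4)oc23)c1)c1c(O)cc(OC)cc1OCc1ccccc1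
F2 | step 9 | rac-5-(benzyloxy)-2-(3-{5-(benzyloxy)-2-[4-(benzyloxy)phenyl]-7-methoxy-4-oxo-4H-chromen-8-yl}-4-methoxyphenyl)-7-methoxy-2,3-dihydro-4H-chromen-4-one | COc1cc(OCc2ccccc2)c2c(c1)OC(c1ccc(OC)c(-c3c(OC)cc(OCc4ccccc4)c4c(=O)cc(-c5ccc(OCc6ccccc6)cc5)oc34)c1)CC2=O
F3 | step 9 | (2S)-5-(benzyloxy)-2-(3-{5-(benzyloxy)-2-[4-(benzyloxy)phenyl]-7-methoxy-4-oxo-4H-chromen-8-yl}-4-methoxyphenyl)-7-methoxy-2,3-dihydro-4H-chromen-4-one | COc1cc(OCc2ccccc2)c2c(c1)O[C@H](c1ccc(OC)c(-c3c(OC)cc(OCc4ccccc4)c4c(=O)cc(-c5ccc(OCc6ccccc6)cc5)oc34)c1)CC2=O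
F4 | step 6 | (1E,5S)-5-(3-{5-(benzyloxy)-2-[4-(benzyloxy)phenyl]-7-methoxy-4-oxo-4H-chromen-8-yl}-4-methoxyphenyl)-5-hydroxy-1-methoxypent-1-en-3-one | CO/C=C/C(=O)C[C@H](O)c1ccc(OC)c(-c2c(OC)cc(OCc3ccccc3)c3c(=O)cc(-c4ccc(OCc5ccccc5)cc4)oc23)c1
F5 | step 7 | (2S)-2-(3-{5-(benzyloxy)-2-[4-(benzyloxy)phenyl]-7-methoxy-4-oxo-4H-chromen-8-yl}-4-methoxyphenyl)-5-iodo-2,3-dihydro-4H-pyran-4-one | O=C1C(I)=CO[C@H](c2ccc(OC)c(-c3c(OC)cc(OCc4ccccc4)c4c(=O)cc(-c5ccc(OCc6ccccc6)cc5)oc34)c2)C1
F6 | step 7 | (2S)-2-(3-{5-(benzyloxy)-2-[4-(benzyloxy)phenyl]-7-methoxy-4-oxo-4H-chromen-8-yl}-4-methoxyphenyl)-4a-iodo-5,7-dimethoxy-5-(trimethylsilyloxy)-2,3,4a,5,8,8a-hexahydro-4H-chromen-4-one, cis-fused, diastereomer mixture at C4a, C5 and C8a | COC1=CC(OC)(O[Si](C)(C)C)C2(I)C(=O)C[C@@H](c3ccc(OC)c(-c4c(OC)cc(OCc5ccccc5)c5c(=O)cc(-c6ccc(OCc7ccccc7)cc6)oc45)c3)OC2C1
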